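**Analysis of the target**

Derrisdione A (24) is a 2,2-dimethyl-2H-chromene whose benzene ring (ring A) is substituted at every carbon. C5 carries a methoxy group, C6 an aryl 1,2-dione ending in a 4-hydroxyphenyl ring (ring B), C7 a free hydroxyl, C8 a 3-methylbut-2-enyl (prenyl) group, and C8a and C4a the pyran oxygen and pyran carbon. There is no stereocentre and no stereogenic double bond, so no configuration has to be controlled. The sensitive functions are the vicinal diketone (electrophilic, degraded by strong base, condensed by 1,2-diamines, able to form a hemiketal with the C7 hydroxyl), the prenyl group beside a free phenol (closed to a chroman by acid, attacked by electrophilic oxidants), the electron-rich chromene alkene and two free phenols. The difficulty is regiochemical: three oxygens must be told apart (one methylated, one free, one in the pyran) and three carbon groups must be placed on the three nucleophilic positions of a phloroglucinol-type ring, which electrophilic substitution distinguishes poorly. A second difficulty is reaching the dione oxidation level beside two oxidisable alkenes. The plan rests on the strict alternation around ring A: oxygen on C5, C7 and C8a, carbon on C4a, C6 and C8. A ketene and an oxygenated alkyne give exactly this pattern when they are stitched into a benzene ring, so ring A can come from two acyclic pieces that already hold the methoxy group, the masked dione, the prenyl group and the C8a oxygen, with C4a left as the only ring CH for the pyran.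

**Retrosynthetic reasoning**

Pyran ring. The C4a–C4 and O1–C2 bonds of 24 are cut last, giving triol 22 and the enal 23. C4a is the only unsubstituted carbon of ring A and has a hydroxyl (C8a) on one side and a methyl ether (C5) on the other, so the annulation has one possible site and one possible ring oxygen. Closing the pyran at the end also keeps the acid- and oxidant-sensitive chromene alkene out of every earlier step. Forward, the reaction must alkylate C4a with the enal, lose water to an ortho-quinone methide and close by oxa-6π electrocyclisation.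

Protecting groups and the dione. Triol 22 is traced through the diphenol acetate 21 to the fully protected dione 20, and the two carbonyl groups of 20 to the diaryl alkyne of 19. An alkyne is chosen as the masked dione because it is inert to the bases, organometallic reagents, light and heat used before it, is slim enough to sit between two ortho substituents, and brings both carbons to the ketone level in one catalytic oxygen-transfer step. Acetate 19 comes from phenol 18. The C7 hydroxyl must be capped because a free ortho hydroxyl would add to the metal-activated alkyne (5-endo closure to a benzofuran) or to the neighbouring prenyl group.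

Ring A. Phenol 18 is cut across four bonds into diazo ketone 10 and siloxyalkyne 14: C4a–C5 (Wolff shift), C7–C8 and C8a–C4a ([2+2] cycloaddition) and C6–C7 (6π closure). This cut is preferred to any substitution on a preformed arene because each oxygen arrives with its identity fixed by its origin: the C5 methyl ether comes from 10, the C8a silyl ether from 14, and the free C7 hydroxyl from the ketene carbonyl. The three carbon substituents are likewise placed by connectivity (alkyne at C6 from 10, prenyl at C8 from 14, hydrogen at C4a from the diazo carbon). Forward, the step must generate vinylketene 15 and pass through cyclobutenone 16 and dienylketene 17 with one regiochemistry of ketene–alkyne union.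

Diazo ketone. The diazo group of 10 is introduced by diazo transfer to methyl ketone 8 through its trifluoroacetyl derivative 9. Acylating a diazoalkane with the corresponding unsaturated acid chloride is avoided because conjugated acid chlorides invite dipolar addition to the C=C bond, and reaching the acid would need aqueous base that strips the aryl silyl ether. Enynone 8 is cut at its C=C bond (the future C5–C6 bond of ring A) into ynal 5 and ketophosphonate 7, which delivers the methoxy and acetyl groups together. Phosphonate 7 comes from the diazo phosphonate 6 by O–H insertion.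

Ynal. Aldehyde 5 comes from propargylic alcohol 4 by oxidation, 4 from aryl iodide 2 and alkynol 3 by C(sp2)–C(sp) coupling, and 2 from phenol 1 by silylation. The silyl ether is put on first so that no free phenol meets the coupling, the phosphonate anion or the amide base.

Siloxyalkyne. Compound 14 is the O-silyl derivative of ynolate 13, which comes from ester 12 by a one-carbon carbenoid homologation in which the prenyl carbon migrates. Ester 12 comes from acid 11 by alkylation of the carboxylate, not by acid catalysis, which would lactonise it.

**Alternatives that were turned down**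

Alternative 1: Both aryl–carbonyl bonds of the dione are cut, leaving the oxalyl unit as 1,4-dimethylpiperazine-2,3-dione A2. In the forward step [5-methoxy-7-(methoxymethoxy)-2,2-dimethyl-8-(3-methylbut-2-enyl)-2H-chromen-6-yl]lithium A3 would add to one amide carbonyl of A2, the stable tetrahedral adduct would let 4-(methoxymethoxy)phenyllithium A4 add to the other, and hydrolysis would give Derrisdione A bis(methoxymethyl) ether A1.
- For: the dione arrives at its final oxidation level with no oxidation beside the two alkenes, and on this point the alternative is stronger than the chosen route. Lithiation at C6 is also well directed by two flanking ether oxygens.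
- Against: it presupposes the fully substituted chromene, so it does not address the ring A pattern. A3 is a doubly ortho-substituted aryllithium attacking an amide, and its generation competes with deprotonation of the benzylic–allylic CH2 of the prenyl group. The final acidic removal of two methoxymethyl ethers exposes the chromene alkene and the prenyl/C7–OH pair to acid.
- Comparison: the chosen route accepts one chemoselective alkyne oxidation and in return builds the substitution pattern itself and ends with base- and fluoride-labile protecting groups only.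

Alternative 2: The three pyran bonds C4a–C4, C8a–O1 and O1–C2 are cut through an aryne across C4a–C8a. A fluoride source would convert 3-methoxy-5-(methoxymethoxy)-6-(3-methylbut-2-enyl)-2-(trimethylsilyl)phenyl trifluoromethanesulfonate A6 into the aryne. Addition to the carbonyl group of 23, opening of the benzoxete to an ortho-quinone methide and oxa-6π closure would give 5-methoxy-7-(methoxymethoxy)-2,2-dimethyl-8-(3-methylbut-2-enyl)-2H-chromene A5.
- For: the conditions are neutral and cold, and the methoxy group next to C4a should steer the oxygen to C8a. In mildness it is stronger than the final condensation of the chosen route.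
- Against: the aryne carbon C8a sits next to the prenyl group, and intramolecular ene reaction with its allylic hydrogens is a fast aryne pathway. Precursor A6 is itself a pentasubstituted benzene whose preparation repeats the ring A problem. The step makes only the easiest ring and leaves C6 to be acylated afterwards, which adds steps.
- Comparison: the chosen route puts its key step where the difficulty lies and leaves for the pyran a condensation that has a single possible site.

Alternative 3: The C8–CH2 bond of the prenyl group and the C4a–C4 and O1–C2 bonds are traced to two O-alkyl groups in 1-[4-(tert-butyldimethylsilyloxy)phenyl]-2-[2-methoxy-6-(2-methylbut-3-en-2-yloxy)-4-(2-methylbut-3-yn-2-yloxy)phenyl]ethane-1,2-dione A8. Gentle heating would move the tertiary allyl group from O7 to C8 by aromatic Claisen rearrangement (C6 is blocked). Stronger heating would send the propargyl group from O8a to C4a, and a 1,5-hydrogen shift and oxa-6π closure would give the ring B tert-butyldimethylsilyl ether of Derrisdione A, A7.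
- For: no reagent is needed, ring A needs no protecting group, and the first event blocks C8 for the second. In step count and atom economy it is stronger than the chosen route.
- Against: the outcome depends on the order of two thermal events, and a propargyl shift before the allyl shift would deliver the pyran to C8. The tertiary allyl ether on the hydrogen-bonded, hindered C7 oxygen ortho to an acyl group is hard to make and ionises easily. The dione must survive prolonged heating, and the benzil precursor needs a selective mono-methylation and two different O-alkylations.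
- Comparison: the chosen route fixes all six positions by which atom is bonded to which, not by competing rates.

Key step: step 9

Remark on the chemistry: ring B is carried as its tert-butyldimethylsilyl ether and the C8a oxygen as its triisopropylsilyl ether; compounds 6 (Bestmann–Ohira reagent) and 23 are assumed to be purchasable.

**Route**

Step 1
Reactants: 1 4-iodophenol
Product: 2 tert-butyl(4-iodophenoxy)dimethylsilane
Conditions: TBSCl, imidazole, DMF, rt
Reagents that add atoms: tert-butyldimethylsilyl chloride, CC(C)(C)[Si](C)(C)Cl
Why: Silylation of a phenol with the silyl chloride and imidazole (base and silyl-transfer catalyst); the ether masks the acidic OH for the coupling, the phosphonate anion and the amide base to come.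

Step 2
Reactants: 2 tert-butyl(4-iodophenoxy)dimethylsilane; 3 prop-2-yn-1-ol
Product: 4 3-[4-(tert-butyldimethylsilyloxy)phenyl]prop-2-yn-1-ol
Conditions: PdCl2(PPh3)2 (2 mol%), CuI (4 mol%), Et3N, THF, rt
Reagents that add atoms: none
Why: Sonogashira coupling; the aryl iodide adds oxidatively to zerovalent palladium at room temperature and the copper acetylide of 3 transmetalates, and the silyl ether and the free primary alcohol are tolerated.

Step 3
Reactants: 4 3-[4-(tert-butyldimethylsilyloxy)phenyl]prop-2-yn-1-ol
Product: 5 3-[4-(tert-butyldimethylsilyloxy)phenyl]prop-2-ynal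
Conditions: Dess–Martin periodinane, CH2Cl2, 0 °C → rt
Reagents that add atoms: none
Why: Dess–Martin oxidation of a propargylic alcohol to the ynal under non-basic conditions that spare the aryl silyl ether; the ynal is a good Michael acceptor and should be used at once.

Step 4
Reactants: 6 dimethyl (1-diazo-2-oxopropyl)phosphonate
Product: 7 dimethyl (1-methoxy-2-oxopropyl)phosphonate (racemic)
Conditions: Rh2(OAc)4 (1 mol%), MeOH (5 equiv), ClCH2CH2Cl, 60 °C
Reagents that add atoms: methanol, CO
Why: Rhodium-carbenoid O–H insertion; the dirhodium catalyst turns the diazo phosphonate into an electrophilic carbenoid that methanol captures (oxonium ylide, proton shift), and the new stereocentre is racemic and disappears in step 5.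

Step 5
Reactants: 5 3-[4-(tert-butyldimethylsilyloxy)phenyl]prop-2-ynal; 7 dimethyl (1-methoxy-2-oxopropyl)phosphonate
Product: 8 (Z)-6-[4-(tert-butyldimethylsilyloxy)phenyl]-3-methoxyhex-3-en-5-yn-2-one
Conditions: 7, NaH, THF, 0 °C; then 5, −78 → 0 °C
Reagents that add atoms: none
Why: Horner–Wadsworth–Emmons olefination with a stabilised β-ketophosphonate anion that adds 1,2 to the ynal; elimination should place the larger acetyl group trans to the alkynyl group (Z isomer), and a minor E isomer would be removed by chromatography or equilibrated with a trace of iodine.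

Step 6
Reactants: 8 (Z)-6-[4-(tert-butyldimethylsilyloxy)phenyl]-3-methoxyhex-3-en-5-yn-2-one
Product: 10 (Z)-6-[4-(tert-butyldimethylsilyloxy)phenyl]-1-diazo-3-methoxyhex-3-en-5-yn-2-one, via trifluoroacetyl ketone 9 (not isolated)
Conditions: LiN(SiMe3)2, THF, −78 °C; CF3CO2CH2CF3; dilute HCl wash, concentrate; then MsN3, Et3N, H2O, MeCN, rt
Reagents that add atoms: methanesulfonyl azide, CS(=O)(=O)N=[N+]=[N-]; 2,2,2-trifluoroethyl trifluoroacetate, O=C(OCC(F)(F)F)C(F)(F)F (its acyl group stays only in intermediate 9)
Why: Detrifluoroacetylative diazo transfer; enolisation is possible only at the methyl group, Claisen acylation gives the activated 1,3-diketone 9, and the sulfonyl azide transfers N2 to the central carbon with loss of the trifluoroacetyl group as the sulfonamide, the standard entry to α′-diazo enones that avoids dipolar addition to the C=C bond.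

Step 7
Reactants: 11 4-methylpent-3-enoic acid
Product: 12 methyl 4-methylpent-3-enoate
Conditions: MeI, K2CO3, DMF, rt
Reagents that add atoms: iodomethane, CI
Why: SN2 alkylation of the carboxylate under mild base, chosen over acid-catalysed esterification because strong acid would lactonise the β,γ-unsaturated acid; room temperature keeps the double bond out of conjugation.

Step 8
Reactants: 12 methyl 4-methylpent-3-enoate
Product: 14 triisopropyl[(5-methylhex-4-en-1-yn-1-yl)oxy]silane, via lithium ynolate 13 (not isolated)
Conditions: CH2Br2, lithium 2,2,6,6-tetramethylpiperidide, THF, −78 °C; n-BuLi, −78 °C → rt; TIPSCl, −78 °C → rt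
Reagents that add atoms: dibromomethane, BrCBr; chlorotriisopropylsilane, CC(C)[Si](Cl)(C(C)C)C(C)C
Why: Kowalski ester homologation; dibromomethyllithium adds to the ester, the α,α-dibromoketone enolate undergoes bromine–lithium exchange and 1,2-shift of the prenyl carbon to the carbenoid centre to give ynolate 13, which a bulky silyl chloride traps on oxygen.

Step 9
Reactants: 10 (Z)-6-[4-(tert-butyldimethylsilyloxy)phenyl]-1-diazo-3-methoxyhex-3-en-5-yn-2-one; 14 triisopropyl[(5-methylhex-4-en-1-yn-1-yl)oxy]silane
Product: 18 2-{[4-(tert-butyldimethylsilyloxy)phenyl]ethynyl}-3-methoxy-6-(3-methylbut-2-enyl)-5-(triisopropylsilyloxy)phenol, via vinylketene 15 (not isolated), via cyclobutenone 16 (not isolated), via dienylketene 17 (not isolated)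
Conditions: 14 (1.5 equiv), hν (365 nm), degassed ClCH2CH2Cl, rt; then 80 °C
Reagents that add atoms: none
Why: Light expels N2 from 10 and the methoxyenynyl group migrates to the former diazo carbon (Wolff rearrangement, C4a–C5 bond) to give vinylketene 15. The ketene and the electron-rich alkyne 14 then join in a polarised [2+2] cycloaddition in which the prenyl-bearing carbon of 14, nucleophilic because it is β to oxygen, attacks the ketene carbonyl carbon (C7–C8) and the siloxy carbon bonds to the ketene CH (C8a–C4a), giving cyclobutenone 16. Reversible 4π electrocyclic opening of 16 gives dienylketene 17, and the rotamer with the alkenyl group turned towards the ketene closes the six-membered carbocycle (ring A) by disrotatory 6π electrocyclisation (C6–C7), after which the cyclohexadienone tautomerises to phenol 18. The closest known reaction is the photochemical variant of the Danheiser benzannulation of α′-diazo enones with siloxyalkynes, which gives resorcinol monosilyl ethers. No stereocentre survives (C4 of 16 is transient), so the only selectivity needed is the regiochemistry of the [2+2] step, which the polarity of the ynol ether and the ketene secures. The Z enol ether keeps the arylalkyne remote from the ketene in 15, so that a Moore-type closure onto the alkyne is not possible, and puts the alkyne on the outside in the 6π step. Long-wavelength light and an excess of 14 are chosen to limit excitation of the tolane product and to capture the ketene quickly.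

Step 10
Reactants: 18 2-{[4-(tert-butyldimethylsilyloxy)phenyl]ethynyl}-3-methoxy-6-(3-methylbut-2-enyl)-5-(triisopropylsilyloxy)phenol
Product: 19 2-{[4-(tert-butyldimethylsilyloxy)phenyl]ethynyl}-3-methoxy-6-(3-methylbut-2-enyl)-5-(triisopropylsilyloxy)phenyl acetate
Conditions: Ac2O, Et3N, DMAP (cat.), CH2Cl2, 0 °C → rt
Reagents that add atoms: acetic anhydride, CC(=O)OC(C)=O
Why: DMAP-catalysed acylation of the flanked but acidic phenol; the acetate prevents the C7 oxygen from adding to the metal-activated alkyne or to the prenyl group in step 11.

Step 11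
Reactants: 19 2-{[4-(tert-butyldimethylsilyloxy)phenyl]ethynyl}-3-methoxy-6-(3-methylbut-2-enyl)-5-(triisopropylsilyloxy)phenyl acetate
Product: 20 2-{2-[4-(tert-butyldimethylsilyloxy)phenyl]-2-oxoacetyl}-3-methoxy-6-(3-methylbut-2-enyl)-5-(triisopropylsilyloxy)phenyl acetate
Conditions: PdCl2 (10 mol%), DMSO, 120 °C
Reagents that add atoms: dimethyl sulfoxide, CS(C)=O
Why: Palladium-catalysed oxidation of a diarylalkyne to the benzil with the sulfoxide as oxygen donor (divalent palladium activates the alkyne, two sulfoxide molecules deliver oxygen and leave as sulfide); the trisubstituted prenyl alkene binds divalent palladium far less well than the alkyne, and no electrophilic oxygen-transfer reagent is present.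

Step 12
Reactants: 20 2-{2-[4-(tert-butyldimethylsilyloxy)phenyl]-2-oxoacetyl}-3-methoxy-6-(3-methylbut-2-enyl)-5-(triisopropylsilyloxy)phenyl acetate
Product: 22 1-[2,4-dihydroxy-6-methoxy-3-(3-methylbut-2-enyl)phenyl]-2-(4-hydroxyphenyl)ethane-1,2-dione, via diphenol acetate 21 (not isolated)
Conditions: Bu4NF, THF, 0 °C; then MeOH, K2CO3 (cat.), rt; aq NH4Cl work-up
Reagents that add atoms: none
Why: Fluoride cleaves both aryl silyl ethers, each a good leaving group para to a ketone, and the basic methanol that follows transesterifies the activated aryl acetate; cold, short treatment limits base-induced reactions of the dione.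

Step 13
Reactants: 22 1-[2,4-dihydroxy-6-methoxy-3-(3-methylbut-2-enyl)phenyl]-2-(4-hydroxyphenyl)ethane-1,2-dione; 23 3-methylbut-2-enal
Product: 24 Derrisdione A, 1-[7-hydroxy-5-methoxy-2,2-dimethyl-8-(3-methylbut-2-enyl)-2H-chromen-6-yl]-2-(4-hydroxyphenyl)ethane-1,2-dione
Conditions: pyridine, 110 °C (sealed tube)
Reagents that add atoms: none
Why: Base-mediated condensation of a phenol with an enal (chromenylation); the phenolate attacks through C4a, the only free ring position and activated by three oxygen substituents, loss of water gives an ortho-quinone methide, and oxa-6π electrocyclisation onto the C8a oxygen closes the pyran, with pyridine chosen because primary-amine catalysts would condense with the dione.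

**Compound list**

1 | 4-iodophenol | Oc1ccc(I)cc1 | starting material
2 | tert-butyl(4-iodophenoxy)dimethylsilane | CC(C)(C)[Si](C)(C)Oc1ccc(I)cc1 | intermediate
3 | prop-2-yn-1-ol | C#CCO | starting material
4 | 3-[4-(tert-butyldimethylsilyloxy)phenyl]prop-2-yn-1-ol | OCC#Cc1ccc(O[Si](C)(C)C(C)(C)C)cc1 | intermediate
5 | 3-[4-(tert-butyldimethylsilyloxy)phenyl]prop-2-ynal | O=CC#Cc1ccc(O[Si](C)(C)C(C)(C)C)cc1 | intermediate
6 | dimethyl (1-diazo-2-oxopropyl)phosphonate | COP(=O)(OC)C(=[N+]=[N-])C(C)=O | starting material
7 | dimethyl (1-methoxy-2-oxopropyl)phosphonate (racemic) | COC(C(C)=O)P(=O)(OC)OC | intermediate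
8 | (Z)-6-[4-(tert-butyldimethylsilyloxy)phenyl]-3-methoxyhex-3-en-5-yn-2-one | CC(=O)/C(OC)=C/C#Cc1ccc(O[Si](C)(C)C(C)(C)C)cc1 | intermediate
9 | (Z)-8-[4-(tert-butyldimethylsilyloxy)phenyl]-1,1,1-trifluoro-5-methoxyoct-5-en-7-yne-2,4-dione | O=C(CC(=O)/C(OC)=C/C#Cc1ccc(O[Si](C)(C)C(C)(C)C)cc1)C(F)(F)F | intermediate (not isolated)
10 | (Z)-6-[4-(tert-butyldimethylsilyloxy)phenyl]-1-diazo-3-methoxyhex-3-en-5-yn-2-one | [N-]=[N+]=CC(=O)/C(OC)=C/C#Cc1ccc(O[Si](C)(C)C(C)(C)C)cc1 | intermediate
11 | 4-methylpent-3-enoic acid | CC(C)=CCC(O)=O | starting material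
12 | methyl 4-methylpent-3-enoate | COC(=O)CC=C(C)C | intermediate
13 | lithium 5-methylhex-4-en-1-yn-1-olate | [Li+].[O-]C#CCC=C(C)C | intermediate (not isolated)
14 | triisopropyl[(5-methylhex-4-en-1-yn-1-yl)oxy]silane | CC(C)=CCC#CO[Si](C(C)C)(C(C)C)C(C)C | intermediate
15 | (Z)-6-[4-(tert-butyldimethylsilyloxy)phenyl]-3-methoxyhexa-1,3-dien-5-yn-1-one | O=C=C/C(OC)=C/C#Cc1ccc(O[Si](C)(C)C(C)(C)C)cc1 | intermediate (not isolated)
16 | 4-{(Z)-4-[4-(tert-butyldimethylsilyloxy)phenyl]-1-methoxybut-1-en-3-yn-1-yl}-2-(3-methylbut-2-enyl)-3-(triisopropylsilyloxy)cyclobut-2-en-1-one (racemic at C4) | O=C1C(CC=C(C)C)=C(O[Si](C(C)C)(C(C)C)C(C)C)C1/C(OC)=C/C#Cc1ccc(O[Si](C)(C)C(C)(C)C)cc1 | intermediate (not isolated)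
17 | (3E,5Z)-8-[4-(tert-butyldimethylsilyloxy)phenyl]-5-methoxy-2-(3-methylbut-2-enyl)-3-(triisopropylsilyloxy)octa-1,3,5-trien-7-yn-1-one | O=C=C(CC=C(C)C)/C(O[Si](C(C)C)(C(C)C)C(C)C)=C\C(OC)=C\C#Cc1ccc(O[Si](C)(C)C(C)(C)C)cc1 | intermediate (not isolated)
18 | 2-{[4-(tert-butyldimethylsilyloxy)phenyl]ethynyl}-3-methoxy-6-(3-methylbut-2-enyl)-5-(triisopropylsilyloxy)phenol | COc1cc(O[Si](C(C)C)(C(C)C)C(C)C)c(CC=C(C)C)c(O)c1C#Cc1ccc(O[Si](C)(C)C(C)(C)C)cc1 | intermediate
19 | 2-{[4-(tert-butyldimethylsilyloxy)phenyl]ethynyl}-3-methoxy-6-(3-methylbut-2-enyl)-5-(triisopropylsilyloxy)phenyl acetate | COc1cc(O[Si](C(C)C)(C(C)C)C(C)C)c(CC=C(C)C)c(OC(C)=O)c1C#Cc1ccc(O[Si](C)(C)C(C)(C)C)cc1 | intermediate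
20 | 2-{2-[4-(tert-butyldimethylsilyloxy)phenyl]-2-oxoacetyl}-3-methoxy-6-(3-methylbut-2-enyl)-5-(triisopropylsilyloxy)phenyl acetate | COc1cc(O[Si](C(C)C)(C(C)C)C(C)C)c(CC=C(C)C)c(OC(C)=O)c1C(=O)C(=O)c1ccc(O[Si](C)(C)C(C)(C)C)cc1 | intermediate
21 | 5-hydroxy-2-[2-(4-hydroxyphenyl)-2-oxoacetyl]-3-methoxy-6-(3-methylbut-2-enyl)phenyl acetate | COc1cc(O)c(CC=C(C)C)c(OC(C)=O)c1C(=O)C(=O)c1ccc(O)cc1 | intermediate (not isolated)
22 | 1-[2,4-dihydroxy-6-methoxy-3-(3-methylbut-2-enyl)phenyl]-2-(4-hydroxyphenyl)ethane-1,2-dione | COc1cc(O)c(CC=C(C)C)c(O)c1C(=O)C(=O)c1ccc(O)cc1 | intermediate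
23 | 3-methylbut-2-enal | CC(C)=CC=O | starting material
24 | Derrisdione A | COc1c2c(c(CC=C(C)C)c(O)c1C(=O)C(=O)c1ccc(O)cc1)OC(C)(C)C=C2 | target

**Step count and risk**

Total step count: 13. Longest linear sequence: 10 steps (steps 1, 2, 3, 5, 6, 9, 10, 11, 12, 13).

Step 9 (key step).
- What may go wrong: the conjugated aryl-enyne absorbs the light, so the enol ether double bond may photoisomerise, bringing the alkyne next to the ketene and opening a diradical closure onto it. The ortho-alkynylphenol product may photocyclise, and the ketene may be captured by the product phenol or dimerise before it meets 14.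
- Fallback (sets out from 7 and 14, returns at 19): the aryl chromophore is left out of the photochemical step and the aryl–alkyne bond is made afterwards. Olefination of 7 with purchased 3-(trimethylsilyl)prop-2-ynal F1 (NaH, THF) would give (Z)-3-methoxy-6-(trimethylsilyl)hex-3-en-5-yn-2-one F2. The two-stage diazo transfer of step 6 would give (Z)-1-diazo-3-methoxy-6-(trimethylsilyl)hex-3-en-5-yn-2-one F3. Irradiation with 14 followed by heating should give 3-methoxy-6-(3-methylbut-2-enyl)-5-(triisopropylsilyloxy)-2-[(trimethylsilyl)ethynyl]phenol F4. Brief K2CO3 in methanol at 0 °C would remove the C-silyl group to give 2-ethynyl-3-methoxy-6-(3-methylbut-2-enyl)-5-(triisopropylsilyloxy)phenol F5. Acetylation (Ac2O, Et3N, DMAP) would give 2-ethynyl-3-methoxy-6-(3-methylbut-2-enyl)-5-(triisopropylsilyloxy)phenyl acetate F6, and Sonogashira coupling of F6 with 2 (PdCl2(PPh3)2, CuI, Et3N, rt) would rejoin the route at 19.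

Step 11.
- What may go wrong: partial loss of the silyl or acetyl groups at 120 °C, followed by oxypalladation of the freed phenol onto the prenyl group or the alkyne, or attack of divalent palladium on the prenyl alkene.
- Fallback (sets out from 19, returns at 20): the two oxygens are introduced in separate, milder operations. Gold-catalysed hydration (Ph3PAuNTf2, wet dioxane, 60 °C), assisted by the neighbouring acetate carbonyl, should give 2-{2-[4-(tert-butyldimethylsilyloxy)phenyl]acetyl}-3-methoxy-6-(3-methylbut-2-enyl)-5-(triisopropylsilyloxy)phenyl acetate F7; the opposite orientation of water addition would lead to the same dione. Base-mediated aerobic α-oxidation of the benzylic ketone (DABCO, air, DMF, 80 °C) would then give 20.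

Step 13.
- What may go wrong: slow C-alkylation at C4a of the acyl-deactivated, hydrogen-bonded ring, base-induced degradation or hemiketalisation of the dione in hot pyridine, and self-condensation of the enal.
- Fallback (sets out from 18, returns at 24): the pyran is closed before the dione exists, on the more nucleophilic alkynyl resorcinol, where an amine-salt catalyst can be used. Buffered desilylation (Bu4NF, AcOH, THF, 0 °C) would give 4-[(4-hydroxyphenyl)ethynyl]-5-methoxy-2-(3-methylbut-2-enyl)benzene-1,3-diol F8. Condensation with 23 (ethylenediammonium diacetate, toluene, 60 °C) would give 6-[(4-hydroxyphenyl)ethynyl]-5-methoxy-2,2-dimethyl-8-(3-methylbut-2-enyl)-2H-chromen-7-ol F9. Acetylation of both phenols would give 4-{[7-acetoxy-5-methoxy-2,2-dimethyl-8-(3-methylbut-2-enyl)-2H-chromen-6-yl]ethynyl}phenyl acetate F10. Alkyne oxidation as in step 11 would give 4-{2-[7-acetoxy-5-methoxy-2,2-dimethyl-8-(3-methylbut-2-enyl)-2H-chromen-6-yl]-2-oxoacetyl}phenyl acetate F11, and methanolysis (K2CO3, MeOH, rt) would give 24.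

Step 8.
- What may go wrong: the lithium amide or dibromomethyllithium may enolise the doubly activated α-CH2 of 12 in place of adding to the ester, and base may shift the skipped double bond into conjugation.
- Fallback (sets out from 12, returns at 13): the ynolate is made by oxidising an acetylide instead of by carbenoid rearrangement. Reduction of 12 (i-Bu2AlH, CH2Cl2, −78 °C) would give 4-methylpent-3-enal F12, used crude. Dibromoolefination (CBr4, PPh3, CH2Cl2, 0 °C) would give 1,1-dibromo-5-methylhexa-1,4-diene F13, and n-BuLi (2 equiv, THF, −78 °C) would give lithium 5-methylhex-4-en-1-yn-1-ide F14. Oxidation with t-BuOOLi (−78 → 0 °C) would give ynolate 13, which is silylated as in step 8 to 14.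

**Further compounds**

F1 | step 9 | 3-(trimethylsilyl)prop-2-ynal (purchased) | O=CC#C[Si](C)(C)C
F2 | step 9 | (Z)-3-methoxy-6-(trimethylsilyl)hex-3-en-5-yn-2-one | CC(=O)/C(OC)=C/C#C[Si](C)(C)C
F3 | step 9 | (Z)-1-diazo-3-methoxy-6-(trimethylsilyl)hex-3-en-5-yn-2-one | [N-]=[N+]=CC(=O)/C(OC)=C/C#C[Si](C)(C)C
F4 | step 9 | 3-methoxy-6-(3-methylbut-2-enyl)-5-(triisopropylsilyloxy)-2-[(trimethylsilyl)ethynyl]phenol | COc1cc(O[Si](C(C)C)(C(C)C)C(C)C)c(CC=C(C)C)c(O)c1C#C[Si](C)(C)C
F5 | step 9 | 2-ethynyl-3-methoxy-6-(3-methylbut-2-enyl)-5-(triisopropylsilyloxy)phenol | COc1cc(O[Si](C(C)C)(C(C)C)C(C)C)c(CC=C(C)C)c(O)c1C#C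
F6 | step 9 | 2-ethynyl-3-methoxy-6-(3-methylbut-2-enyl)-5-(triisopropylsilyloxy)phenyl acetate | COc1cc(O[Si](C(C)C)(C(C)C)C(C)C)c(CC=C(C)C)c(OC(C)=O)c1C#C
F7 | step 11 | 2-{2-[4-(tert-butyldimethylsilyloxy)phenyl]acetyl}-3-methoxy-6-(3-methylbut-2-enyl)-5-(triisopropylsilyloxy)phenyl acetate | COc1cc(O[Si](C(C)C)(C(C)C)C(C)C)c(CC=C(C)C)c(OC(C)=O)c1C(=O)Cc1ccc(O[Si](C)(C)C(C)(C)C)cc1
F8 | step 13 | 4-[(4-hydroxyphenyl)ethynyl]-5-methoxy-2-(3-methylbut-2-enyl)benzene-1,3-diol | COc1cc(O)c(CC=C(C)C)c(O)c1C#Cc1ccc(O)cc1
F9 | step 13 | 6-[(4-hydroxyphenyl)ethynyl]-5-methoxy-2,2-dimethyl-8-(3-methylbut-2-enyl)-2H-chromen-7-ol | COc1c2C=CC(C)(C)Oc2c(CC=C(C)C)c(O)c1C#Cc1ccc(O)cc1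
F10 | step 13 | 4-{[7-acetoxy-5-methoxy-2,2-dimethyl-8-(3-methylbut-2-enyl)-2H-chromen-6-yl]ethynyl}phenyl acetate | COc1c2C=CC(C)(C)Oc2c(CC=C(C)C)c(OC(C)=O)c1C#Cc1ccc(OC(C)=O)cc1
F11 | step 13 | 4-{2-[7-acetoxy-5-methoxy-2,2-dimethyl-8-(3-methylbut-2-enyl)-2H-chromen-6-yl]-2-oxoacetyl}phenyl acetate | COc1c2C=CC(C)(C)Oc2c(CC=C(C)C)c(OC(C)=O)c1C(=O)C(=O)c1ccc(OC(C)=O)cc1
F12 | step 8 | 4-methylpent-3-enal | CC(C)=CCC=O
F13 | step 8 | 1,1-dibromo-5-methylhexa-1,4-diene | CC(C)=CCC=C(Br)Br
F14 | step 8 | lithium 5-methylhex-4-en-1-yn-1-ide | [Li+].[C-]#CCC=C(C)C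
A1 | alternative 1 | Derrisdione A bis(methoxymethyl) ether | COc1c2c(c(CC=C(C)C)c(OCOC)c1C(=O)C(=O)c1ccc(OCOC)cc1)OC(C)(C)C=C2
A2 | alternative 1 | 1,4-dimethylpiperazine-2,3-dione | CN1CCN(C)C(=O)C1=O
A3 | alternative 1 | [5-methoxy-7-(methoxymethoxy)-2,2-dimethyl-8-(3-methylbut-2-enyl)-2H-chromen-6-yl]lithium | [Li]c1c(OC)c2C=CC(C)(C)Oc2c(CC=C(C)C)c1OCOC
A4 | alternative 1 | 4-(methoxymethoxy)phenyllithium | [Li]c1ccc(OCOC)cc1
A5 | alternative 2 | 5-methoxy-7-(methoxymethoxy)-2,2-dimethyl-8-(3-methylbut-2-enyl)-2H-chromene | COc1cc(OCOC)c(CC=C(C)C)c2OC(C)(C)C=Cc12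
A6 | alternative 2 | 3-methoxy-5-(methoxymethoxy)-6-(3-methylbut-2-enyl)-2-(trimethylsilyl)phenyl trifluoromethanesulfonate | COc1cc(OCOC)c(CC=C(C)C)c(OS(=O)(=O)C(F)(F)F)c1[Si](C)(C)C
A7 | alternative 3 | Derrisdione A tert-butyldimethylsilyl ether (ring B) | COc1c2c(c(CC=C(C)C)c(O)c1C(=O)C(=O)c1ccc(O[Si](C)(C)C(C)(C)C)cc1)OC(C)(C)C=C2
A8 | alternative 3 | 1-[4-(tert-butyldimethylsilyloxy)phenyl]-2-[2-methoxy-6-(2-methylbut-3-en-2-yloxy)-4-(2-methylbut-3-yn-2-yloxy)phenyl]ethane-1,2-dione | COc1cc(OC(C)(C)C#C)cc(OC(C)(C)C=C)c1C(=O)C(=O)c1ccc(O[Si](C)(C)C(C)(C)C)cc1
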